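Follow every mole of coupling partner, taken here as the limiting reagent, through the noon run, where the target stands still from 2.50 min on.

common to all: catalyst 0.50 mM

| charge | starting material | coupling partner | second substrate | temperature | remark | time |
|---|---|---|---|---|---|---|
| winter | 0.070 M | 0.090 M | 0.050 M | 42 °C | run made earlier |  |
| noon | 0.11 M | 0.090 M | 0.050 M | 59 °C | run made earlier |  |
| summer | 0.050 M | 0.090 M | 0.025 M | 42 °C | run made earlier |  |
| maple | 0.050 M | 0.0900 M | 0.0500 M |  | at 35 °C until 5.0 min, from then on at 65 °C | 15 min |
| cedar | 0.050 M | 0.0900 M | 0.0500 M | 35 °C |  | 15 min |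
| alder | 0.050 M | 0.0900 M | 0.0500 M | 65 °C |  | 15 min |

| run | time / min | target / % | starting material / % |
|---|---|---|---|
| winter | 1.50 | 19.1 | 81.2 |
| winter | 3.00 | 27.8 | 72.6 |
| winter | 5.00 | 33.6 | 67.1 |
| winter | 6.00 | 35.5 | 64.9 |
| winter | 8.00 | 36.8 | 63.2 |
| winter | 10.0 | 38.5 | 61.2 |
| winter | 12.0 | 39.8 | 61.9 |
| noon | 0.500 | 13.6 | 85.9 |
| noon | 1.00 | 19.2 | 80.6 |
| noon | 1.50 | 21.9 | 78.4 |
| noon | 2.00 | 23.9 | 76.6 |
| noon | 2.50 | 23.4 | 75.8 |
| noon | 3.00 | 23.5 | 76.9 |
| noon | 4.00 | 23.4 | 75.9 |
| summer | 2.50 | 29.5 | 69.8 |
| summer | 5.00 | 42.4 | 57.1 |
| summer | 8.00 | 49.3 | 50.3 |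
| summer | 10.0 | 53.1 | 47.2 |
| summer | 12.0 | 54.2 | 44.9 |

(scatter of a reading: 0.5 percentage points)

- the analysis behind the earlier runs scatters by 0.5 percentage points, standard deviation

* the flask with the highest amount of target, in percent of the starting material charged ("all alike" if they lie within 1.5 percentage points) (maple / cedar / alder / all alike)
* final target, as a percentage of the starting material charged, in maple
* final target, as a percentage of the starting material charged, in cedar
* final target, as a percentage of the starting material charged, in alder

Reckoning one coupling partner per target and per second product, the noon books read: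

- charged: 0.090 M
- into target: 23.4% of 0.11 M, or 0.0257 M
- into second substrate, at most its charge: 0.050 M
- elsewhere or still unused, at least: 0.0143 M

Target takes 28.6% of the partner charged. Noon's 0.267 is a lifetime count, the natural logarithm of charged starting material over what has not become target. Its pace up to the first reading is 0.141 min⁻¹ in winter and 0.140 min⁻¹ in summer, with 0.070 M and 0.050 M of starting material charged. My reckoning therefore carries counts between flasks, not molarities.

Alder, at 65 °C against noon's 59 °C and with the same partner charge, is lent noon's count as an estimate:

target in alder, about 23.4%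

Cedar, at 35 °C against winter's 42 °C and running 15 min against 12.0 min, is lent winter's last count as an estimate, 0.507, which means 39.8% of target.

Maple takes winter's count at 5.00 min, 0.409, for its cold stage. Winter's pace just after that time, against its early pace, is taken as the share of partner left. That share earns its part of noon's count once heated:

share left: 0.205
count: 0.464, target about 37.1%

This is rough, since winter is warmer than maple's cold stage. Still, cedar comes out ahead of maple, and maple ahead of alder.

The forecast named maple, with 55.3% in maple, 51.7% in cedar and 50% in alder, reading that “The target stalls at almost the same absolute level in all runs”.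

The flasks give 35.3% in maple, 46.0% in cedar and 21.2% in alder, so cedar holds the most.

    starting material + coupling partner + catalyst → catalyst + target (k = 3200 L² mol⁻² min⁻¹, Ea = 41.0 kJ mol⁻¹)
    second substrate + coupling partner + catalyst → catalyst + second product (k = 12000 L² mol⁻² min⁻¹, Ea = 38.0 kJ mol⁻¹)
    coupling partner → decomposed reagent (k = 0.0370 min⁻¹, Ea = 97.0 kJ mol⁻¹)
    target → over-reaction product (k = 2.70 × 10⁻⁴ min⁻¹, Ea = 108 kJ mol⁻¹)
    (constants at 35 °C)

At the start of cedar, decomposition takes coupling partner at 0.037 min⁻¹, against 0.380 min⁻¹ for the two couplings together. From the coldest to the hottest flask, decomposition speeds up 28.8 times and the coupling to target 4.1 times, and alder ends with 0.0463 M of decomposed reagent against 0.0143 M in cedar. Alder's count from its unconverted starting material is 0.288, beside noon's 0.267. Cedar's is 0.618, and its neighbour charged with 0.013 M of starting material reaches 0.810.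

The runs were computed from invented constants.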